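**Retrosynthetic overview**

- The target is 3,5,4'-trihydroxy-7-methoxy-8-prenylflavone. The plan rests on its ring A, a phloroglucinol with oxygens on C5, C7 and C8a and the C4 acyl carbon on C4a (the acetate pattern of a chalcone), in which only the C7 oxygen is methylated and C8 is prenylated.
- Ring C (O1–C2 bond and the C3 hydroxyl) is disconnected last, by Algar–Flynn–Oyamada oxidation of a 2'-hydroxychalcone whose future C5 oxygen is blocked as a MOM ether, so that the prenyl-flanked oxygen becomes O1.
- Ring A is disconnected at C4a–C8a: Claisen fold of a 4-methoxy-3-prenyl-2-pyranone carrying a cinnamoylmethyl group at C6. This is a masked tetraketide whose enol ether becomes the C7 methyl ether and whose C3 prenyl group becomes the C8 prenyl group.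
- The pyranone comes from lateral acylation of 4-methoxy-6-methyl-3-prenyl-2-pyranone (triacetic acid lactone, prenyl bromide, then O-methylation) with the Weinreb amide of MOM-protected 4-hydroxycinnamic acid.
- Ring order: ring B and the sacrificial pyranone are bought; ring A is formed in step 6 and ring C in step 8.

Key step: step 6

Remark on the chemistry: the target has no stereocentre, so nothing has to be set; the only stereogenic carbons of the route belong to a transient racemic dihydroflavonol and vanish in the same flask. β-Dicarbonyl compounds are drawn as keto tautomers. 4-(Methoxymethoxy)benzaldehyde and N-methoxy-N-methylacetamide, used only in a fallback, are taken as purchased reagents.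

**Route**

Step 1
Reactants: 1 4-hydroxy-6-methyl-2H-pyran-2-one (1.5 equiv); 2 1-bromo-3-methylbut-2-ene
Product: 3 4-hydroxy-6-methyl-3-(3-methylbut-2-en-1-yl)-2H-pyran-2-one
Conditions: KOH (1.5 equiv), H2O, 0 °C → rt
Reagents that add atoms: none
Why: C-alkylation (allylic SN2) of the ambident potassium enolate of the vinylogous acid at C3; water hydrogen-bonds the enolate oxygens and so steers the soft primary allylic bromide to carbon, and the excess of 1 should limit 3,3-dialkylation.

Step 2
Reactants: 3 4-hydroxy-6-methyl-3-(3-methylbut-2-en-1-yl)-2H-pyran-2-one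
Product: 4 4-methoxy-6-methyl-3-(3-methylbut-2-en-1-yl)-2H-pyran-2-one
Conditions: Me2SO4, K2CO3, acetone, reflux
Reagents that add atoms: dimethyl sulfate, COS(=O)(=O)OC
Why: Williamson-type O-methylation with a hard electrophile, which should alkylate the C4 oxygen and keep the 2-pyranone rather than the 4-pyranone form, as is usual for triacetic acid lactones under these conditions.

Step 3
Reactants: 5 (E)-4-hydroxycinnamic acid
Product: 6 (2E)-3-(4-hydroxyphenyl)-N-methoxy-N-methylprop-2-enamide
Conditions: MeNHOMe·HCl, EDC·HCl, HOBt (cat.), N-methylmorpholine, CH2Cl2/DMF, 0 °C → rt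
Reagents that add atoms: N,O-dimethylhydroxylamine hydrochloride, CNOC.Cl
Why: carbodiimide/HOBt amide coupling, in which the active ester is aminolysed by the hydroxylamine far faster than it acylates the phenol, so the phenol needs no protection and the E alkene is untouched.

Step 4
Reactants: 6 (2E)-3-(4-hydroxyphenyl)-N-methoxy-N-methylprop-2-enamide
Product: 7 (2E)-N-methoxy-3-[4-(methoxymethoxy)phenyl]-N-methylprop-2-enamide
Conditions: MOMCl, iPr2NEt, CH2Cl2, 0 °C → rt
Reagents that add atoms: chloromethyl methyl ether, COCCl
Why: phenol alkylation with an α-chloro ether (MOM ether formation); the acetal is stable to the lithium amide, magnesium alkoxide and hydroxide bases of the later steps.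

Step 5
Reactants: 4 4-methoxy-6-methyl-3-(3-methylbut-2-en-1-yl)-2H-pyran-2-one (1.5 equiv); 7 (2E)-N-methoxy-3-[4-(methoxymethoxy)phenyl]-N-methylprop-2-enamide
Product: 8 4-methoxy-6-{(3E)-4-[4-(methoxymethoxy)phenyl]-2-oxobut-3-en-1-yl}-3-(3-methylbut-2-en-1-yl)-2H-pyran-2-one
Conditions: LiN(iPr)2 (1.6 equiv), THF, −78 °C; then 7, −78 → −30 °C; then AcOH, −78 °C
Reagents that add atoms: none
Why: kinetic deprotonation of the 6-methyl group gives the vinylogous lactone enolate (C3 is blocked, so ring metalation cannot compete), and its acylation by the Weinreb amide stops at the chelated tetrahedral adduct, so the enone and the acidic methylene of 8 appear only on work-up and neither over-addition nor conjugate addition can follow.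

Step 6
Reactants: 8 4-methoxy-6-{(3E)-4-[4-(methoxymethoxy)phenyl]-2-oxobut-3-en-1-yl}-3-(3-methylbut-2-en-1-yl)-2H-pyran-2-one
Product: 10 (2E)-1-[2,6-dihydroxy-4-methoxy-3-(3-methylbut-2-en-1-yl)phenyl]-3-[4-(methoxymethoxy)phenyl]prop-2-en-1-one, via ring-opened methyl ester 9 (not isolated)
Conditions: Mg(OMe)2 (8 equiv), MeOH, reflux, argon; then cold 0.5 M HCl to pH 5; crude product taken on at once
Reagents that add atoms: none
Why: Methoxide adds to the lactone carbonyl of the pyranone and opens it to methyl ester 9, in which the future C7 carbonyl stays masked as its methyl enol ether and the ester and the keto chain stay cis on the enol-ether double bond because that geometry is inherited from the ring. The magnesium-chelated enolate of the methylene between the two free ketones (future C4a) then attacks the ester carbon (future C8a) in a 6-exo-trig Claisen (Dieckmann-type) closure; methoxide leaves and the acylcyclohexadienone tautomerises to the phenol, which closes ring A. The closest known reaction type is the biomimetic Claisen cyclisation of 3,5,7-triketo esters and of 6-(2-oxoalkyl)-4-methoxy-2-pyranones to acylphloroglucinols under Mg(OMe)2, the laboratory counterpart of the chalcone synthase fold. No stereocentre is formed and the E enone is not touched. The step needs Claisen closure to win over aldol closure, relactonisation and Michael addition to the enone: the enol ether removes the C7 carbonyl as an aldol acceptor, the prenyl group makes the only other carbon nucleophile within six-membered reach (the ester α-carbon) quaternary so that its aldol adduct cannot aromatise and reverts, relactonisation and oxa-Michael additions are reversible, and aromatisation to the magnesium bis-phenoxide drains all these equilibria.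

Step 7
Reactants: 10 (2E)-1-[2,6-dihydroxy-4-methoxy-3-(3-methylbut-2-en-1-yl)phenyl]-3-[4-(methoxymethoxy)phenyl]prop-2-en-1-one
Product: 11 (2E)-1-[2-hydroxy-4-methoxy-6-(methoxymethoxy)-3-(3-methylbut-2-en-1-yl)phenyl]-3-[4-(methoxymethoxy)phenyl]prop-2-en-1-one
Conditions: MOMCl (1.05 equiv), iPr2NEt, CH2Cl2, −20 → 0 °C
Reagents that add atoms: chloromethyl methyl ether, COCCl
Why: kinetically controlled phenol alkylation (MOM ether formation) at the hydroxyl on C6', which has a single ortho substituent, whereas the hydroxyl on C2' is flanked by the acyl and prenyl groups and is held in the stronger chelate to the carbonyl by the buttressing prenyl group; once one ether is in place the remaining phenol is fully chelated, which should hold back bis-protection.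

Step 8
Reactants: 11 (2E)-1-[2-hydroxy-4-methoxy-6-(methoxymethoxy)-3-(3-methylbut-2-en-1-yl)phenyl]-3-[4-(methoxymethoxy)phenyl]prop-2-en-1-one
Product: 13 3-hydroxy-7-methoxy-5-(methoxymethoxy)-2-[4-(methoxymethoxy)phenyl]-8-(3-methylbut-2-en-1-yl)-4H-chromen-4-one, via trans-dihydroflavonol 12 (not isolated)
Conditions: 30% aq H2O2, 2 M aq NaOH, MeOH/THF, 0 °C → rt; then AcOH to pH 6
Reagents that add atoms: hydrogen peroxide, OO
Why: Algar–Flynn–Oyamada oxidation, in which the C2' phenoxide (the only free phenol) closes 6-endo onto the β-carbon of the enone, directly or through the chalcone epoxide, with hydroxylation of the α-carbon by hydroperoxide to give racemic trans-dihydroflavonol 12, which alkaline peroxide dehydrogenates to the flavonol so that the ring oxygen ends up next to the prenyl-bearing C8; nucleophilic alkaline H2O2 does not epoxidise the electron-rich prenyl alkene, and the two stereocentres of 12 are erased when ring C becomes aromatic.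

Step 9
Reactants: 13 3-hydroxy-7-methoxy-5-(methoxymethoxy)-2-[4-(methoxymethoxy)phenyl]-8-(3-methylbut-2-en-1-yl)-4H-chromen-4-one
Product: 14 3,5-dihydroxy-2-(4-hydroxyphenyl)-7-methoxy-8-(3-methylbut-2-en-1-yl)-4H-chromen-4-one (isoanhydroicaritin)
Conditions: conc. aq HCl (to ca. 1 M), MeOH/THF, 40 °C
Reagents that add atoms: none
Why: acid-catalysed acetal exchange of both MOM ethers with methanol; the prenyl group has no free ortho hydroxyl (C7 carries a methyl ether, C8a the ring oxygen), so acid-induced chroman formation is excluded, and the mild acid strength and temperature should spare the trisubstituted alkene from Markovnikov addition.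

**Compound list**

1 | 4-hydroxy-6-methyl-2H-pyran-2-one | Cc1cc(O)cc(=O)o1 | starting material
2 | 1-bromo-3-methylbut-2-ene (prenyl bromide) | CC(C)=CCBr | starting material
3 | 4-hydroxy-6-methyl-3-(3-methylbut-2-en-1-yl)-2H-pyran-2-one | Cc1cc(O)c(CC=C(C)C)c(=O)o1 | intermediate
4 | 4-methoxy-6-methyl-3-(3-methylbut-2-en-1-yl)-2H-pyran-2-one | COc1cc(C)oc(=O)c1CC=C(C)C | intermediate
5 | (E)-4-hydroxycinnamic acid | O=C(O)/C=C/c1ccc(O)cc1 | starting material
6 | (2E)-3-(4-hydroxyphenyl)-N-methoxy-N-methylprop-2-enamide | CON(C)C(=O)/C=C/c1ccc(O)cc1 | intermediate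
7 | (2E)-N-methoxy-3-[4-(methoxymethoxy)phenyl]-N-methylprop-2-enamide | CON(C)C(=O)/C=C/c1ccc(OCOC)cc1 | intermediate
8 | 4-methoxy-6-{(3E)-4-[4-(methoxymethoxy)phenyl]-2-oxobut-3-en-1-yl}-3-(3-methylbut-2-en-1-yl)-2H-pyran-2-one | COc1cc(CC(=O)/C=C/c2ccc(OCOC)cc2)oc(=O)c1CC=C(C)C | intermediate
9 | methyl (2E,8E)-3-methoxy-9-[4-(methoxymethoxy)phenyl]-2-(3-methylbut-2-en-1-yl)-5,7-dioxonona-2,8-dienoate (magnesium chelate in the flask, not isolated) | COC(=O)/C(CC=C(C)C)=C(/OC)CC(=O)CC(=O)/C=C/c1ccc(OCOC)cc1 | intermediate
10 | (2E)-1-[2,6-dihydroxy-4-methoxy-3-(3-methylbut-2-en-1-yl)phenyl]-3-[4-(methoxymethoxy)phenyl]prop-2-en-1-one | COc1cc(O)c(C(=O)/C=C/c2ccc(OCOC)cc2)c(O)c1CC=C(C)C | intermediate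
11 | (2E)-1-[2-hydroxy-4-methoxy-6-(methoxymethoxy)-3-(3-methylbut-2-en-1-yl)phenyl]-3-[4-(methoxymethoxy)phenyl]prop-2-en-1-one | COCOc1cc(OC)c(CC=C(C)C)c(O)c1C(=O)/C=C/c1ccc(OCOC)cc1 | intermediate
12 | rac-(2R,3R)-3-hydroxy-7-methoxy-5-(methoxymethoxy)-2-[4-(methoxymethoxy)phenyl]-8-(3-methylbut-2-en-1-yl)-2,3-dihydro-4H-chromen-4-one (trans, racemic, one enantiomer drawn, not isolated) | COCOc1ccc(cc1)[C@@H]2[C@H](C(=O)c3c(OCOC)cc(OC)c(CC=C(C)C)c3O2)O | intermediate
13 | 3-hydroxy-7-methoxy-5-(methoxymethoxy)-2-[4-(methoxymethoxy)phenyl]-8-(3-methylbut-2-en-1-yl)-4H-chromen-4-one | COCOc1ccc(cc1)-c1oc2c(CC=C(C)C)c(OC)cc(OCOC)c2c(=O)c1O | intermediate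
14 | 3,5-dihydroxy-2-(4-hydroxyphenyl)-7-methoxy-8-(3-methylbut-2-en-1-yl)-4H-chromen-4-one (isoanhydroicaritin) | COc1cc(O)c2c(=O)c(O)c(-c3ccc(O)cc3)oc2c1CC=C(C)C | target

**Step count**

Total: 9 steps. Longest linear sequence: 7 steps (steps 1, 2, 5, 6, 7, 8, 9 from 1; equally steps 3, 4, 5, 6, 7, 8, 9 from 5).

**Steps most likely to fail**

Step 6. What may go wrong: after ring opening, conjugate addition of methoxide or of the magnesium enolate to the cinnamoyl enone, or oxa-Michael closure to a dihydropyranone, consumes the open chain before the Claisen closure takes place; alternatively the product cyclises to flavanones during work-up. The fallback folds ring A before the styryl unit is attached. It sets out from 4: lateral lithiation (LiN(iPr)2, THF, −78 °C; AcOH quench) and acylation with N-methoxy-N-methylacetamide should give 4-methoxy-3-(3-methylbut-2-en-1-yl)-6-(2-oxopropyl)-2H-pyran-2-one F1. Mg(OMe)2 in refluxing methanol (cold dilute HCl work-up) should open it to methyl (2E)-3-methoxy-2-(3-methylbut-2-en-1-yl)-5,7-dioxooct-2-enoate F2, not isolated, which closes by the same Claisen mode, now on a saturated methyl ketone, to 1-[2,6-dihydroxy-4-methoxy-3-(3-methylbut-2-en-1-yl)phenyl]ethan-1-one F3. MOMCl/iPr2NEt at the less hindered phenol gives 1-[2-hydroxy-4-methoxy-6-(methoxymethoxy)-3-(3-methylbut-2-en-1-yl)phenyl]ethan-1-one F4. Claisen–Schmidt condensation of F4 with 4-(methoxymethoxy)benzaldehyde (KOH, EtOH, rt; dilute HCl neutralisation) comes back to the route at 11.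

Step 8. What may go wrong: the phenoxide closes 5-exo at the α-carbon (aurone formation), the known bias of chalcones substituted at C6', or the oxidation stalls before ring C is aromatic. The fallback closes the six-membered ring first and oxidises afterwards. It sets out from 11: NaOAc in refluxing EtOH should isomerise the chalcone by oxa-Michael addition to racemic 7-methoxy-5-(methoxymethoxy)-2-[4-(methoxymethoxy)phenyl]-8-(3-methylbut-2-en-1-yl)-2,3-dihydro-4H-chromen-4-one F5. Its lithium enolate (LiN(SiMe3)2, THF, −78 °C) is hydroxylated at C3 with 3-phenyl-2-(phenylsulfonyl)oxaziridine (AcOH quench) to give 12, now isolated; this reagent leaves the prenyl alkene alone. Dess–Martin periodinane (CH2Cl2, rt) oxidises the C3 carbinol of 12 to the 3,4-dione, whose enol is the flavonol, so the route is rejoined at 13.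

Step 7. What may go wrong: alkylation does not discriminate well enough between the two chelated phenols, runs on to the bis-ether, or is outrun by amine-catalysed flavanone formation. The fallback lets ring closure, not alkylation, tell the two oxygens apart. It sets out from 10: NaOAc in refluxing EtOH should give the two racemic 5-hydroxyflavanones, 5-hydroxy-7-methoxy-2-[4-(methoxymethoxy)phenyl]-8-(3-methylbut-2-en-1-yl)-2,3-dihydro-4H-chromen-4-one F6 and its isomer 5-hydroxy-7-methoxy-2-[4-(methoxymethoxy)phenyl]-6-(3-methylbut-2-en-1-yl)-2,3-dihydro-4H-chromen-4-one F7, to be separated by chromatography. F7 is reopened to 10 with KOH in MeOH (cold dilute HCl) and recycled. The single, chelated phenol of F6 is protected with excess MOMCl/iPr2NEt (cat. DMAP, CH2Cl2, reflux) to give the flavanone F5 described under the fallback for step 8. Under the NaOH of step 8, F5 opens by E1cB elimination to the phenoxide of 11, so the route is rejoined at 11.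

**Further compounds**

F1 | step 6 | 4-methoxy-3-(3-methylbut-2-en-1-yl)-6-(2-oxopropyl)-2H-pyran-2-one | COc1cc(CC(C)=O)oc(=O)c1CC=C(C)C
F2 | step 6 | methyl (2E)-3-methoxy-2-(3-methylbut-2-en-1-yl)-5,7-dioxooct-2-enoate (not isolated) | COC(=O)/C(CC=C(C)C)=C(/OC)CC(=O)CC(C)=O
F3 | step 6 | 1-[2,6-dihydroxy-4-methoxy-3-(3-methylbut-2-en-1-yl)phenyl]ethan-1-one | COc1cc(O)c(C(C)=O)c(O)c1CC=C(C)C
F4 | step 6 | 1-[2-hydroxy-4-methoxy-6-(methoxymethoxy)-3-(3-methylbut-2-en-1-yl)phenyl]ethan-1-one | COCOc1cc(OC)c(CC=C(C)C)c(O)c1C(C)=O
F5 | step 8 | 7-methoxy-5-(methoxymethoxy)-2-[4-(methoxymethoxy)phenyl]-8-(3-methylbut-2-en-1-yl)-2,3-dihydro-4H-chromen-4-one (racemic) | COCOc1ccc(cc1)C1CC(=O)c2c(OCOC)cc(OC)c(CC=C(C)C)c2O1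
F6 | step 7 | 5-hydroxy-7-methoxy-2-[4-(methoxymethoxy)phenyl]-8-(3-methylbut-2-en-1-yl)-2,3-dihydro-4H-chromen-4-one (racemic) | COCOc1ccc(cc1)C1CC(=O)c2c(O)cc(OC)c(CC=C(C)C)c2O1
F7 | step 7 | 5-hydroxy-7-methoxy-2-[4-(methoxymethoxy)phenyl]-6-(3-methylbut-2-en-1-yl)-2,3-dihydro-4H-chromen-4-one (racemic) | COCOc1ccc(cc1)C1CC(=O)c2c(O)c(CC=C(C)C)c(OC)cc2O1
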